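**Retrosynthetic overview**

1. The target is (S)-2-heptadecyl-5,7-dihydroxy-6,8-dimethylchroman-4-one. The plan rests on ring A, a fully substituted benzene in which the oxygen-bearing carbons C5, C7 and C8a alternate with the carbon-bearing carbons C4a, C6 and C8.
2. The pyranone ring is closed last, at C4–C4a, by Friedel–Crafts acylation of an (S)-3-aryloxyicosanoic acid; hydrogenolysis of two benzyl ethers then gives the target.
3. Ring A is made by benzannulation of a 3-benzyloxy-2,4-dimethylcyclobutenone (C5 to C8 with O5, O7 and both methyls) with an (S)-alkyl ethynyl ether (C4a and C8a, with O1–C2 and the stereocentre already attached). C4a–C5 and C8–C8a are formed; C5–C6 is cleaved and re-formed.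
4. The cyclobutenone comes from methylketene and 1-(benzyloxy)propyne, itself made from benzyl formate by dichloromethylenation and elimination. The ethynyl ether comes from stearoyl chloride and Meldrum's acid by asymmetric hydrogenation (sets C2), reduction, monosilylation and the trichloroethylene ynol ether synthesis.
5. Ring order: ring A (step 9), then the oxygen heterocycle (step 13).

Key step: step 9

Remark: atom labels (O1, C2, C4a, C5 to C8a) are those of the chroman-4-one target. The cyclobutenone partner is used as the racemate, because its sp3 carbon becomes aromatic C6.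

**Route**

Step 1
Reactants: 1 benzyl formate
Product: 2 benzyl 2,2-dichlorovinyl ether
Conditions: PPh3 (3 equiv), CCl4 (10 equiv), THF, 60 °C
Reagents that add atoms: carbon tetrachloride (ClC(Cl)(Cl)Cl)
Why: Wittig-type dichloromethylenation: PPh3 and CCl4 give the ylide Ph3P=CCl2, which should olefinate the formyl carbonyl, the most electrophilic of ester carbonyls, to the 1,1-dichloroalkenyl ether.

Step 2
Reactants: 2 benzyl 2,2-dichlorovinyl ether
Product: 5 1-(benzyloxy)prop-1-yne, via benzyl chloroethynyl ether 3 (not isolated), via lithium (benzyloxy)ethynide 4 (not isolated)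
Conditions: n-BuLi (2.2 equiv), THF, −78 to −40 °C; MeI, DMPU, −78 °C to rt; product kept cold and used at once
Reagents that add atoms: iodomethane (CI)
Why: Elimination route to alkynyl ethers: n-BuLi removes the vinylic hydrogen of 2, loss of LiCl gives chloroalkyne 3, chlorine–lithium exchange with the second equivalent gives acetylide 4, and 4 should be C-methylated by iodomethane in the dipolar cosolvent.

Step 3
Reactants: 5 1-(benzyloxy)prop-1-yne; 6 propionyl chloride
Product: 8 3-(benzyloxy)-2,4-dimethylcyclobut-2-en-1-one (racemic), via methylketene 7 (not isolated)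
Conditions: 6 (2 equiv, slow addition), Et3N (2.2 equiv), Et2O, 0 °C to rt
Reagents that add atoms: none
Why: Ketene–alkyne [2+2] cycloaddition: dehydrochlorination of 6 gives methylketene 7, whose carbonyl carbon is attacked by the oxygen-free (methyl-bearing) carbon of ynol ether 5, which should place the benzyloxy group on C3 and the methyls on C2 and C4 of the cyclobutenone.

Step 4
Reactants: 9 stearoyl chloride; 10 Meldrum's acid
Product: 12 methyl 3-oxoicosanoate, via stearoyl Meldrum's acid 11 (not isolated)
Conditions: pyridine, CH2Cl2, 0 °C to rt; then MeOH, reflux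
Reagents that add atoms: methanol (CO)
Why: C-acylation of Meldrum's acid followed by methanolysis with loss of acetone and CO2 (Oikawa–Yonemitsu β-keto ester synthesis) should give the two-carbon-extended β-keto ester.

Step 5
Reactants: 12 methyl 3-oxoicosanoate
Product: 13 methyl (S)-3-hydroxyicosanoate
Conditions: H2 (50 atm), RuCl2[(S)-BINAP] (0.5 mol %), MeOH, 50 °C
Reagents that add atoms: none
Why: Noyori asymmetric hydrogenation of a β-keto ester: the (S)-BINAP complex of divalent ruthenium reduces the chelated ketone from the face that gives the (S)-carbinol, the sense established for 3-oxoalkanoates with an unbranched alkyl chain, and this centre becomes C2 of the target.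

Step 6
Reactants: 13 methyl (S)-3-hydroxyicosanoate
Product: 14 (S)-icosane-1,3-diol
Conditions: LiAlH4, THF, 0 °C to rt
Reagents that add atoms: none
Why: Hydride reduction of the ester to the primary alcohol should leave the carbinol centre untouched.

Step 7
Reactants: 14 (S)-icosane-1,3-diol
Product: 15 (S)-1-(triisopropylsilyloxy)icosan-3-ol
Conditions: TIPSCl (1.05 equiv), imidazole, CH2Cl2, 0 °C
Reagents that add atoms: triisopropylsilyl chloride (CC(C)[Si](Cl)(C(C)C)C(C)C)
Why: Silylation with the bulky chlorosilane should discriminate the primary from the secondary hydroxyl on steric grounds and gives the silyl ether least prone to migration.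

Step 8
Reactants: 15 (S)-1-(triisopropylsilyloxy)icosan-3-ol; 16 trichloroethylene
Product: 21 (S)-3-(ethynyloxy)-1-(triisopropylsilyloxy)icosane, via dichloroacetylene 17 (not isolated), via dichlorovinyl ether 18 (not isolated), via chloroethynyl ether 19 (not isolated), via lithium alkoxyethynide 20 (not isolated)
Conditions: KH, THF, 0 °C; 16, −50 °C to rt; n-BuLi (2.5 equiv), −78 to −40 °C; H2O, −78 °C
Reagents that add atoms: none
Why: Dichlorovinyl ether route to alkynyl ethers (Greene ynol ether synthesis): the potassium alkoxide of 15 eliminates HCl from 16 and adds to the dichloroacetylene 17 so formed to give 18, n-BuLi then effects dehydrochlorination to chloroalkyne 19 and chlorine–lithium exchange to acetylide 20, and a proton quench gives 21 with the carbinol C–O bond never broken, so the (S) configuration should be retained.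

Step 9
Reactants: 8 3-(benzyloxy)-2,4-dimethylcyclobut-2-en-1-one; 21 (S)-3-(ethynyloxy)-1-(triisopropylsilyloxy)icosane
Product: 26 (S)-3-(benzyloxy)-2,4-dimethyl-5-{[1-(triisopropylsilyloxy)icosan-3-yl]oxy}phenol, via vinylketene 22 (not isolated), via vinylcyclobutenone 23 (not isolated), via dienylketene 24 (not isolated), via cyclohexadienone 25 (not isolated)
Conditions: 8 (1.3 equiv), hν (300 nm, quartz), degassed CH2Cl2, 20 °C; then toluene, 80 °C
Reagents that add atoms: none
Why: Light opens cyclobutenone 8 by 4π-electrocyclic cleavage of C5–C6 to vinylketene 22, whose ketene C=C adds [2+2] to the electron-rich triple bond of 21 so that C4a bonds to the ketene carbon C5 and C8a to C8, giving 23. Warming opens 23 (4π) to dienylketene 24, a 6π-electrocyclisation re-forms C5–C6 and so closes the six-membered carbocycle ring A, and enolisation of dienone 25 should give phenol 26. The closest known reaction is the Danheiser benzannulation of cyclobutenones with alkoxyalkynes in its photochemically initiated form. No lasting stereocentre is created: the quaternary carbon of 23 and the sp3 carbon of 25 end up aromatic, and the (S) centre at C2 lies outside the reacting π system. The step needs regioselectivity in the [2+2], which the polarisation of the ynol ether secures (its oxygen-free carbon attacks the ketene carbonyl carbon), so all six ring positions follow from the connectivity of the partners. It also needs the ynol ether to survive until it has cycloadded, which is secured by generating the vinylketene with light at 20 °C and heating only after 21 is consumed, since a secondary alkyl ethynyl ether fragments by retro-ene on heating.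

Step 10
Reactants: 26 (S)-3-(benzyloxy)-2,4-dimethyl-5-{[1-(triisopropylsilyloxy)icosan-3-yl]oxy}phenol
Product: 27 (S)-1,3-bis(benzyloxy)-2,4-dimethyl-5-{[1-(triisopropylsilyloxy)icosan-3-yl]oxy}benzene
Conditions: BnBr, K2CO3, DMF, rt
Reagents that add atoms: benzyl bromide (BrCc1ccccc1)
Why: Williamson etherification of the C5 phenol under mild carbonate conditions should leave the silyl ether intact.

Step 11
Reactants: 27 (S)-1,3-bis(benzyloxy)-2,4-dimethyl-5-{[1-(triisopropylsilyloxy)icosan-3-yl]oxy}benzene
Product: 28 (S)-3-[3,5-bis(benzyloxy)-2,4-dimethylphenoxy]icosan-1-ol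
Conditions: TBAF, THF, 0 °C to rt
Reagents that add atoms: none
Why: Fluoride-induced desilylation should free the primary alcohol without touching the benzyl or aryl alkyl ethers.

Step 12
Reactants: 28 (S)-3-[3,5-bis(benzyloxy)-2,4-dimethylphenoxy]icosan-1-ol
Product: 30 (S)-3-[3,5-bis(benzyloxy)-2,4-dimethylphenoxy]icosanoic acid, via aldehyde 29 (not isolated)
Conditions: TEMPO (0.2 equiv), PhI(OAc)2 (2.5 equiv), CH2Cl2/H2O, rt
Reagents that add atoms: water (O)
Why: Oxoammonium-mediated oxidation (TEMPO with PhI(OAc)2 in wet solvent) should take the alcohol through aldehyde 29 and its hydrate to the acid under weakly acidic, chlorine-free conditions, so that the β-aryloxy aldehyde is not exposed to base and the electron-rich arene is not halogenated.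

Step 13
Reactants: 30 (S)-3-[3,5-bis(benzyloxy)-2,4-dimethylphenoxy]icosanoic acid
Product: 32 (S)-5,7-bis(benzyloxy)-2-heptadecyl-6,8-dimethylchroman-4-one, via mixed anhydride 31 (not isolated)
Conditions: TFAA (1.5 equiv), CH2Cl2, 0 °C to rt
Reagents that add atoms: none
Why: Intramolecular Friedel–Crafts acylation: the acyl trifluoroacetate 31 should acylate C4a, the only unsubstituted arene carbon, which is ortho to two ether oxygens and para to the third, closing the six-membered pyranone ring without involving C2.

Step 14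
Reactants: 32 (S)-5,7-bis(benzyloxy)-2-heptadecyl-6,8-dimethylchroman-4-one
Product: 33 (S)-2-heptadecyl-5,7-dihydroxy-6,8-dimethylchroman-4-one
Conditions: H2 (1 atm), 10% Pd/C, EtOAc, rt
Reagents that add atoms: none
Why: Hydrogenolysis of both aryl benzyl ethers under neutral conditions should leave the ketone, which is conjugated to the trioxygenated ring, and the base-sensitive C2 centre unchanged.

**Compound list**

1 | benzyl formate | O=COCc1ccccc1 | starting material
2 | benzyl 2,2-dichlorovinyl ether | ClC(Cl)=COCc1ccccc1 | intermediate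
3 | benzyl chloroethynyl ether | ClC#COCc1ccccc1 | intermediate
4 | lithium (benzyloxy)ethynide | [Li]C#COCc1ccccc1 | intermediate
5 | 1-(benzyloxy)prop-1-yne | CC#COCc1ccccc1 | intermediate
6 | propionyl chloride | CCC(=O)Cl | starting material
7 | methylketene | CC=C=O | intermediate
8 | 3-(benzyloxy)-2,4-dimethylcyclobut-2-en-1-one (racemic) | CC1C(=O)C(C)=C1OCc1ccccc1 | intermediate
9 | stearoyl chloride | CCCCCCCCCCCCCCCCCC(=O)Cl | starting material
10 | Meldrum's acid (2,2-dimethyl-1,3-dioxane-4,6-dione) | CC1(C)OC(=O)CC(=O)O1 | starting material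
11 | 5-(1-hydroxyoctadecylidene)-2,2-dimethyl-1,3-dioxane-4,6-dione (stearoyl Meldrum's acid) | CCCCCCCCCCCCCCCCCC(O)=C1C(=O)OC(C)(C)OC1=O | intermediate
12 | methyl 3-oxoicosanoate | CCCCCCCCCCCCCCCCCC(=O)CC(=O)OC | intermediate
13 | methyl (S)-3-hydroxyicosanoate | CCCCCCCCCCCCCCCCC[C@H](O)CC(=O)OC | intermediate
14 | (S)-icosane-1,3-diol | CCCCCCCCCCCCCCCCC[C@H](O)CCO | intermediate
15 | (S)-1-(triisopropylsilyloxy)icosan-3-ol | CCCCCCCCCCCCCCCCC[C@H](O)CCO[Si](C(C)C)(C(C)C)C(C)C | intermediate
16 | trichloroethylene | ClC=C(Cl)Cl | starting material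
17 | dichloroacetylene | ClC#CCl | intermediate
18 | (S)-3-[(E)-1,2-dichlorovinyloxy]-1-(triisopropylsilyloxy)icosane | CCCCCCCCCCCCCCCCC[C@H](O/C(Cl)=C\Cl)CCO[Si](C(C)C)(C(C)C)C(C)C | intermediate
19 | (S)-3-(chloroethynyloxy)-1-(triisopropylsilyloxy)icosane | CCCCCCCCCCCCCCCCC[C@H](OC#CCl)CCO[Si](C(C)C)(C(C)C)C(C)C | intermediate
20 | lithium 2-{[(S)-1-(triisopropylsilyloxy)icosan-3-yl]oxy}ethynide | CCCCCCCCCCCCCCCCC[C@H](OC#C[Li])CCO[Si](C(C)C)(C(C)C)C(C)C | intermediate
21 | (S)-3-(ethynyloxy)-1-(triisopropylsilyloxy)icosane | CCCCCCCCCCCCCCCCC[C@H](OC#C)CCO[Si](C(C)C)(C(C)C)C(C)C | intermediate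
22 | 3-(benzyloxy)-2-methylpenta-1,3-dien-1-one (vinylketene, alkene geometry not fixed) | CC=C(OCc1ccccc1)C(C)=C=O | intermediate
23 | 4-[1-(benzyloxy)prop-1-enyl]-4-methyl-3-{[(S)-1-(triisopropylsilyloxy)icosan-3-yl]oxy}cyclobut-2-en-1-one (mixture at ring C4) | CCCCCCCCCCCCCCCCC[C@H](OC1=CC(=O)C1(C)C(OCc2ccccc2)=CC)CCO[Si](C(C)C)(C(C)C)C(C)C | intermediate
24 | 5-(benzyloxy)-4-methyl-3-{[(S)-1-(triisopropylsilyloxy)icosan-3-yl]oxy}hepta-1,3,5-trien-1-one (dienylketene) | CCCCCCCCCCCCCCCCC[C@H](OC(C=C=O)=C(C)C(OCc1ccccc1)=CC)CCO[Si](C(C)C)(C(C)C)C(C)C | intermediate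
25 | 5-(benzyloxy)-4,6-dimethyl-3-{[(S)-1-(triisopropylsilyloxy)icosan-3-yl]oxy}cyclohexa-2,4-dien-1-one (mixture at C6) | CCCCCCCCCCCCCCCCC[C@H](OC1=CC(=O)C(C)C(OCc2ccccc2)=C1C)CCO[Si](C(C)C)(C(C)C)C(C)C | intermediate
26 | (S)-3-(benzyloxy)-2,4-dimethyl-5-{[1-(triisopropylsilyloxy)icosan-3-yl]oxy}phenol | CCCCCCCCCCCCCCCCC[C@H](Oc1cc(O)c(C)c(OCc2ccccc2)c1C)CCO[Si](C(C)C)(C(C)C)C(C)C | intermediate
27 | (S)-1,3-bis(benzyloxy)-2,4-dimethyl-5-{[1-(triisopropylsilyloxy)icosan-3-yl]oxy}benzene | CCCCCCCCCCCCCCCCC[C@H](Oc1cc(OCc2ccccc2)c(C)c(OCc2ccccc2)c1C)CCO[Si](C(C)C)(C(C)C)C(C)C | intermediate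
28 | (S)-3-[3,5-bis(benzyloxy)-2,4-dimethylphenoxy]icosan-1-ol | CCCCCCCCCCCCCCCCC[C@H](Oc1cc(OCc2ccccc2)c(C)c(OCc2ccccc2)c1C)CCO | intermediate
29 | (S)-3-[3,5-bis(benzyloxy)-2,4-dimethylphenoxy]icosanal | CCCCCCCCCCCCCCCCC[C@H](Oc1cc(OCc2ccccc2)c(C)c(OCc2ccccc2)c1C)CC=O | intermediate
30 | (S)-3-[3,5-bis(benzyloxy)-2,4-dimethylphenoxy]icosanoic acid | CCCCCCCCCCCCCCCCC[C@H](Oc1cc(OCc2ccccc2)c(C)c(OCc2ccccc2)c1C)CC(=O)O | intermediate
31 | (S)-3-[3,5-bis(benzyloxy)-2,4-dimethylphenoxy]icosanoic trifluoroacetic anhydride | CCCCCCCCCCCCCCCCC[C@H](Oc1cc(OCc2ccccc2)c(C)c(OCc2ccccc2)c1C)CC(=O)OC(=O)C(F)(F)F | intermediate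
32 | (S)-5,7-bis(benzyloxy)-2-heptadecyl-6,8-dimethylchroman-4-one | CCCCCCCCCCCCCCCCC[C@H]1CC(=O)c2c(OCc3ccccc3)c(C)c(OCc3ccccc3)c(C)c2O1 | intermediate
33 | (S)-2-heptadecyl-5,7-dihydroxy-6,8-dimethylchroman-4-one | CCCCCCCCCCCCCCCCC[C@H]1CC(=O)c2c(O)c(C)c(O)c(C)c2O1 | target

**Step count and risk**

Total step count: 14. Longest linear sequence: 11 steps (steps 4 to 14, from stearoyl chloride 9).

Step 9 (most likely to fail). The secondary ethynyl ether may fragment by retro-ene hydrogen transfer, or its branched alkoxy group may slow the ketene–alkyne [2+2], so that the vinylketene recloses, oligomerises or acylates the phenol instead of entering the cascade. The fallback moves the formation of the O1–C2 bond behind the benzannulation. It sets out from acetylide 4 of step 2, from cyclobutenone 8 and from alcohol 15, and rejoins the route at 27. Acetylide 4 is quenched with water in place of iodomethane to give benzyl ethynyl ether F1, which has no β-hydrogen and is unhindered. Benzannulation of F1 with 8 under the conditions of step 9 should give 3,5-bis(benzyloxy)-2,4-dimethylphenol F2, whose free hydroxyl (flanked by H and methyl) is the one needed, because the two such oxygens of the dimethylphloroglucinol core are related by symmetry. Alcohol 15 is inverted by Mitsunobu esterification (4-nitrobenzoic acid, PPh3, DIAD, THF) to (R)-1-(triisopropylsilyloxy)icosan-3-yl 4-nitrobenzoate F3 and methanolysed (K2CO3, MeOH) to (R)-1-(triisopropylsilyloxy)icosan-3-ol F4. Mitsunobu etherification of F4 with F2 (PPh3, DIAD, toluene) proceeds with inversion and should give 27 directly, so steps 9 and 10 are bypassed.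

Step 8. Under the potassium alkoxide conditions the silyl group may shift from the primary to the secondary oxygen, so that the wrong oxygen is vinylated, or the hindered alkoxide may add incompletely to dichloroacetylene. The fallback builds the triple bond from a formate, as in steps 1 and 2, without forming the alkoxide; it sets out from 15 and rejoins at 21. Alcohol 15 is formylated (acetic formic anhydride, pyridine) to (S)-1-(triisopropylsilyloxy)icosan-3-yl formate F5. Dichloromethylenation of the formate carbonyl (PPh3, CCl4, THF, 60 °C) gives (S)-3-(2,2-dichlorovinyloxy)-1-(triisopropylsilyloxy)icosane F6. Treatment with n-BuLi (2.2 equiv, THF, −78 °C) and then water should give, by way of chloroalkyne 19 and acetylide 20, ynol ether 21.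

Step 13. Acid-induced loss of a benzyl group, trifluoroacetylation of C4a by the reagent, or β-elimination of the aryloxy group from the activated acid may outrun ring closure. The fallback reverses the polarity of the C4–C4a bond formation (aryl nucleophile, acyl electrophile); it sets out from 30 and rejoins at 32. Acid 30 is brominated at C4a, its only free ring position (NBS, MeCN, 0 °C), to give (S)-3-[3,5-bis(benzyloxy)-2-bromo-4,6-dimethylphenoxy]icosanoic acid F7. Amidation (MeNHOMe·HCl, EDC·HCl, N-methylmorpholine, CH2Cl2) gives (S)-3-[3,5-bis(benzyloxy)-2-bromo-4,6-dimethylphenoxy]-N-methoxy-N-methylicosanamide F8. Bromine–lithium exchange with t-BuLi (2.1 equiv, THF, −78 °C) and attack of the aryl carbanion on the amide carbonyl (Parham cyclisation) should give 32.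

**Further compounds**

F1 | step 9 | benzyl ethynyl ether | C#COCc1ccccc1
F2 | step 9 | 3,5-bis(benzyloxy)-2,4-dimethylphenol | Cc1c(O)cc(OCc2ccccc2)c(C)c1OCc1ccccc1
F3 | step 9 | (R)-1-(triisopropylsilyloxy)icosan-3-yl 4-nitrobenzoate | CCCCCCCCCCCCCCCCC[C@@H](OC(=O)c1ccc(cc1)[N+](=O)[O-])CCO[Si](C(C)C)(C(C)C)C(C)C
F4 | step 9 | (R)-1-(triisopropylsilyloxy)icosan-3-ol | CCCCCCCCCCCCCCCCC[C@@H](O)CCO[Si](C(C)C)(C(C)C)C(C)C
F5 | step 8 | (S)-1-(triisopropylsilyloxy)icosan-3-yl formate | CCCCCCCCCCCCCCCCC[C@H](OC=O)CCO[Si](C(C)C)(C(C)C)C(C)C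
F6 | step 8 | (S)-3-(2,2-dichlorovinyloxy)-1-(triisopropylsilyloxy)icosane | CCCCCCCCCCCCCCCCC[C@H](OC=C(Cl)Cl)CCO[Si](C(C)C)(C(C)C)C(C)C
F7 | step 13 | (S)-3-[3,5-bis(benzyloxy)-2-bromo-4,6-dimethylphenoxy]icosanoic acid | CCCCCCCCCCCCCCCCC[C@H](Oc1c(Br)c(OCc2ccccc2)c(C)c(OCc2ccccc2)c1C)CC(=O)O
F8 | step 13 | (S)-3-[3,5-bis(benzyloxy)-2-bromo-4,6-dimethylphenoxy]-N-methoxy-N-methylicosanamide | CCCCCCCCCCCCCCCCC[C@H](Oc1c(Br)c(OCc2ccccc2)c(C)c(OCc2ccccc2)c1C)CC(=O)N(C)OC
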